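**Plan**

- Cuts (chain C1′ on the chroman to C6′ on the cyclohexene; cyclohexene C1″ bears the chain, C2″ the methyl, C6″ the gem-dimethyl): aryl C6–CO2H; diene C2′–C3′ together with C4′–CH3; chain C5′–C6′; chroman O1–C2; and, in the cyclohexene, C1″–C6″ and C2″–C3″ at once.
- Enabling feature: the tetrasubstituted C1″=C2″ olefin lies between quaternary C6″(CH3)2 and C3″H2, with C3″–C4″–C5″–C6″ contiguous. This is the [4+2] adduct of 4-methylpenta-1,3-diene and a but-2-ynoate (ester carbon = C6′) after saturation of C4″=C5″; quaternary C6″ blocks aromatisation.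
- Forward order: the cyclohexadiene ring is made first, then hydrogenated and homologated (ester → alcohol → bromide → terminal alkyne). The chroman is made separately by asymmetric allylic O-alkylation, and its vinyl group is turned into an E-vinyl iodide.
- The fragments are joined by alkyne carboalumination and cross-coupling; the carboxyl group is introduced last from the aryl bromide.
- Stereochemistry: C2 (R) comes from the ligand-controlled palladium allylation; the E-trisubstituted olefin from syn-carboalumination; the E-disubstituted olefin from Takai olefination; both olefins are retained in the coupling.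

Key step: step 1

Assumption: with the E-configured carbonate 16 the (R,R)-ligand is taken to give the (R)-chroman; the sense of induction depends on olefin geometry and ligand hand, so the ligand antipode is used, with no other change, if a pilot run shows the opposite sense.

**Step 1**
Reactants: 1 4-methylpenta-1,3-diene; 2 ethyl but-2-ynoate
Product: 3 ethyl 2,6,6-trimethylcyclohexa-1,4-diene-1-carboxylate
Conditions: 1 (3 equiv), EtAlCl2 (30 mol%), CH2Cl2, −40 → 0 °C
Reagents that add atoms: none
Why: A Lewis-acid-accelerated, normal-electron-demand Diels–Alder reaction: the s-cis conformer of diene 1 (HOMO) adds suprafacially to the EtAlCl2-complexed alkynoate 2 (LUMO) in a concerted but asynchronous [4+2] transition state, in which the unhindered CH2 terminus of the diene bonds first to the β-carbon of the butynoate and the C(CH3)2 terminus then closes onto the α-carbon. The closest known reaction type is the AlCl3- or EtAlCl2-promoted cycloaddition of propiolates and 2-alkynoates with 1,3-dienes to cyclohexa-1,4-diene-1-carboxylates. The six-membered ring is closed by intermolecular [4+2] cycloaddition, both σ bonds coming from one π4s + π2s event without a tether. No stereocentre is formed, because the product is achiral. The selectivity needed is regiochemical (ester carbon next to the quaternary carbon); it is secured by the two methyl donors on C4 of the diene, which put the larger HOMO coefficient on C1 and stabilise positive charge at C4, matched to the larger LUMO coefficient at the β-carbon of the complexed ester. Chemoselectivity over diene oligomerisation, ene reaction and stepwise [2+2] addition rests on the proton-scavenging alkylaluminium Lewis acid, low temperature and excess diene, and the quaternary ring carbon rules out aromatisation of the 1,4-diene.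

**Step 2**
Reactants: 3 ethyl 2,6,6-trimethylcyclohexa-1,4-diene-1-carboxylate
Product: 4 ethyl 2,6,6-trimethylcyclohex-1-ene-1-carboxylate
Conditions: H2 (3 atm), RhCl(PPh3)3 (5 mol%), benzene–EtOH, rt
Reagents that add atoms: none
Why: Homogeneous hydrogenation should reduce the cis-disubstituted C4=C5 bond only, because the bulky rhodium hydride cannot engage the tetrasubstituted, ester-conjugated C1=C2 bond.

**Step 3**
Reactants: 4 ethyl 2,6,6-trimethylcyclohex-1-ene-1-carboxylate
Product: 5 (2,6,6-trimethylcyclohex-1-en-1-yl)methanol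
Conditions: LiAlH4, Et2O, 0 °C → rt; Fieser work-up
Reagents that add atoms: none
Why: Hydride reduction of the hindered conjugated ester should give the allylic alcohol by 1,2-addition, the tetrasubstituted olefin resisting conjugate reduction.

**Step 4**
Reactants: 5 (2,6,6-trimethylcyclohex-1-en-1-yl)methanol
Product: 6 2-(bromomethyl)-1,3,3-trimethylcyclohex-1-ene
Conditions: PBr3 (0.4 equiv), pyridine (cat.), Et2O, −10 °C; crude bromide used at once
Reagents that add atoms: phosphorus tribromide BrP(Br)Br
Why: Bromination of the primary allylic alcohol through its phosphite ester proceeds by SN2 displacement at the primary carbon, the SN2′ position being a fully substituted ring carbon.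

**Step 5**
Reactants: 6 2-(bromomethyl)-1,3,3-trimethylcyclohex-1-ene; 7 trimethyl(prop-1-yn-1-yl)silane
Product: 9 2-(but-3-yn-1-yl)-1,3,3-trimethylcyclohex-1-ene, via silyl alkyne 8 (not isolated)
Conditions: 7, n-BuLi, THF, −78 → −20 °C; then 6, −78 °C → rt; then MeOH, K2CO3, rt
Reagents that add atoms: none
Why: SN2 alkylation of the primary allylic bromide by the propargylic lithium reagent (the silyl group suppresses allenyl products and SN2′ attack is sterically blocked), followed by methanolysis of the alkynyl C–Si bond, should give the terminal alkyne.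

**Step 6**
Reactants: 10 4-bromo-2-iodophenol; 11 but-3-en-2-ol
Product: 12 4-(5-bromo-2-hydroxyphenyl)butan-2-one
Conditions: Pd(OAc)2 (3 mol%), NaHCO3 (2.5 equiv), n-Bu4NCl (1 equiv), DMF, 50 °C
Reagents that add atoms: none
Why: Jeffery-type Heck reaction of the aryl iodide with a secondary allylic alcohol: aryl insertion at the terminal carbon, β-hydride elimination toward the carbinol and tautomerisation give the saturated methyl ketone, and the aryl bromide does not react with ligand-free palladium at this temperature.

**Step 7**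
Reactants: 12 4-(5-bromo-2-hydroxyphenyl)butan-2-one; 13 triethyl phosphonoacetate
Product: 14 ethyl (2E)-5-(5-bromo-2-hydroxyphenyl)-3-methylpent-2-enoate
Conditions: 13 (1.3 equiv), NaH (2.4 equiv), THF, 0 → 60 °C; Z-isomer removed by chromatography
Reagents that add atoms: none
Why: Horner–Wadsworth–Emmons olefination of the methyl ketone (the extra base holds the phenol as its phenoxide) should favour the E-enoate; the minor Z-isomer is removed because olefin geometry fixes the sense of the later asymmetric cyclisation.

**Step 8**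
Reactants: 14 ethyl (2E)-5-(5-bromo-2-hydroxyphenyl)-3-methylpent-2-enoate
Product: 15 4-bromo-2-[(3E)-5-hydroxy-3-methylpent-3-en-1-yl]phenol
Conditions: i-Bu2AlH (3.3 equiv), CH2Cl2, −78 → 0 °C; Rochelle salt work-up
Reagents that add atoms: none
Why: 1,2-Reduction of the enoate should give the E-allylic alcohol without change of olefin geometry, and the aryl bromide is inert to the hydride.

**Step 9**
Reactants: 15 4-bromo-2-[(3E)-5-hydroxy-3-methylpent-3-en-1-yl]phenol
Product: 16 (2E)-5-(5-bromo-2-hydroxyphenyl)-3-methylpent-2-en-1-yl methyl carbonate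
Conditions: ClCO2Me (1.05 equiv), pyridine (1.5 equiv), CH2Cl2, −30 °C
Reagents that add atoms: methyl chloroformate COC(=O)Cl
Why: Chemoselective O-acylation: with pyridine as the only base the neutral primary allylic alcohol should be acylated faster than the neutral, less nucleophilic phenol.

**Step 10**
Reactants: 16 (2E)-5-(5-bromo-2-hydroxyphenyl)-3-methylpent-2-en-1-yl methyl carbonate
Product: 17 (2R)-6-bromo-2-ethenyl-2-methyl-3,4-dihydro-2H-chromene
Conditions: Pd2(dba)3·CHCl3 (2 mol%), (R,R)-DACH-phenyl Trost ligand (6 mol%), AcOH (1 equiv), CH2Cl2, rt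
Reagents that add atoms: none
Why: Intramolecular Trost asymmetric allylic alkylation: ionisation to the π-allylpalladium complex and 6-exo attack of the phenol at the substituted allyl terminus inside the chiral pocket of the ligand set the quaternary C2 stereocentre, acetic acid speeding π–σ–π equilibration so that the faster-cyclising diastereomeric complex is funnelled to the (R)-chroman.

**Step 11**
Reactants: 17 (2R)-6-bromo-2-ethenyl-2-methyl-3,4-dihydro-2H-chromene
Product: 18 (2R)-6-bromo-2-methyl-3,4-dihydro-2H-chromene-2-carbaldehyde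
Conditions: O3, CH2Cl2–MeOH, −78 °C (indicator dye end point); then Me2S, → rt
Reagents that add atoms: ozone [O-][O+]=O
Why: Ozonolysis with reductive work-up cleaves the only olefin to the aldehyde; the quaternary α-carbon cannot epimerise and the bromo-substituted arene should survive at −78 °C.

**Step 12**
Reactants: 18 (2R)-6-bromo-2-methyl-3,4-dihydro-2H-chromene-2-carbaldehyde
Product: 19 (2R)-6-bromo-2-[(E)-2-iodoethenyl]-2-methyl-3,4-dihydro-2H-chromene
Conditions: CrCl2 (6 equiv), CHI3 (2 equiv), THF–dioxane, 0 °C → rt, dark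
Reagents that add atoms: iodoform IC(I)I
Why: Takai olefination: the gem-dichromium species from iodoform adds to the hindered, non-enolisable aldehyde and elimination should give the E-vinyl iodide.

**Step 13**
Reactants: 9 2-(but-3-yn-1-yl)-1,3,3-trimethylcyclohex-1-ene; 19 (2R)-6-bromo-2-[(E)-2-iodoethenyl]-2-methyl-3,4-dihydro-2H-chromene
Product: 21 (2R)-6-bromo-2-methyl-2-[(1E,3E)-4-methyl-6-(2,6,6-trimethylcyclohex-1-en-1-yl)hexa-1,3-dien-1-yl]-3,4-dihydro-2H-chromene, via alkenylalane 20 (not isolated)
Conditions: 9, AlMe3 (2 equiv), Cp2ZrCl2 (0.25 equiv), CH2Cl2, 0 °C → rt; volatiles removed in vacuo; then 19, ZnCl2 (0.5 equiv), Pd(PPh3)4 (5 mol%), THF, rt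
Reagents that add atoms: trimethylaluminium C[Al](C)C
Why: Negishi zirconium-catalysed carboalumination adds CH3 and Al syn across the terminal alkyne (Al at the terminal carbon), fixing the E-trisubstituted olefin, and the zinc-assisted palladium-catalysed Negishi coupling with the vinyl iodide proceeds with retention at both sp2 carbons; oxidative addition to the C–I bond should be far faster than to the aryl bromide or ionisation of the tertiary allylic ether.

**Step 14**
Reactants: 21 (2R)-6-bromo-2-methyl-2-[(1E,3E)-4-methyl-6-(2,6,6-trimethylcyclohex-1-en-1-yl)hexa-1,3-dien-1-yl]-3,4-dihydro-2H-chromene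
Product: 23 (2R)-2-methyl-2-[(1E,3E)-4-methyl-6-(2,6,6-trimethylcyclohex-1-en-1-yl)hexa-1,3-dien-1-yl]-3,4-dihydro-2H-chromene-6-carboxylic acid, via aryllithium 22 (not isolated)
Conditions: t-BuLi (2.05 equiv), THF, −78 °C; CO2 (gas), −78 → 0 °C; cold dilute HCl to pH 3
Reagents that add atoms: carbon dioxide O=C=O
Why: Bromine–lithium exchange at −78 °C should outrun any addition of the alkyllithium to the hindered diene, and carboxylation of the aryllithium gives the acid directly; the stereocentre and both olefins are untouched.

**Compound list**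

1 | 4-methylpenta-1,3-diene | C=CC=C(C)C | starting material
2 | ethyl but-2-ynoate | CC#CC(=O)OCC | starting material
3 | ethyl 2,6,6-trimethylcyclohexa-1,4-diene-1-carboxylate | CCOC(=O)C1=C(C)CC=CC1(C)C | intermediate
4 | ethyl 2,6,6-trimethylcyclohex-1-ene-1-carboxylate | CCOC(=O)C1=C(C)CCCC1(C)C | intermediate
5 | (2,6,6-trimethylcyclohex-1-en-1-yl)methanol | OCC1=C(C)CCCC1(C)C | intermediate
6 | 2-(bromomethyl)-1,3,3-trimethylcyclohex-1-ene | BrCC1=C(C)CCCC1(C)C | intermediate
7 | trimethyl(prop-1-yn-1-yl)silane | CC#C[Si](C)(C)C | starting material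
8 | trimethyl[4-(2,6,6-trimethylcyclohex-1-en-1-yl)but-1-yn-1-yl]silane | C[Si](C)(C)C#CCCC1=C(C)CCCC1(C)C | intermediate
9 | 2-(but-3-yn-1-yl)-1,3,3-trimethylcyclohex-1-ene | C#CCCC1=C(C)CCCC1(C)C | intermediate
10 | 4-bromo-2-iodophenol | Oc1ccc(Br)cc1I | starting material
11 | but-3-en-2-ol (racemic) | CC(O)C=C | starting material
12 | 4-(5-bromo-2-hydroxyphenyl)butan-2-one | CC(=O)CCc1cc(Br)ccc1O | intermediate
13 | triethyl phosphonoacetate | CCOC(=O)CP(=O)(OCC)OCC | starting material
14 | ethyl (2E)-5-(5-bromo-2-hydroxyphenyl)-3-methylpent-2-enoate | CCOC(=O)/C=C(\C)CCc1cc(Br)ccc1O | intermediate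
15 | 4-bromo-2-[(3E)-5-hydroxy-3-methylpent-3-en-1-yl]phenol | OC/C=C(\C)CCc1cc(Br)ccc1O | intermediate
16 | (2E)-5-(5-bromo-2-hydroxyphenyl)-3-methylpent-2-en-1-yl methyl carbonate | COC(=O)OC/C=C(\C)CCc1cc(Br)ccc1O | intermediate
17 | (2R)-6-bromo-2-ethenyl-2-methyl-3,4-dihydro-2H-chromene | C=C[C@@]1(C)CCc2cc(Br)ccc2O1 | intermediate
18 | (2R)-6-bromo-2-methyl-3,4-dihydro-2H-chromene-2-carbaldehyde | O=C[C@@]1(C)CCc2cc(Br)ccc2O1 | intermediate
19 | (2R)-6-bromo-2-[(E)-2-iodoethenyl]-2-methyl-3,4-dihydro-2H-chromene | I/C=C/[C@@]1(C)CCc2cc(Br)ccc2O1 | intermediate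
20 | dimethyl[(1E)-2-methyl-4-(2,6,6-trimethylcyclohex-1-en-1-yl)but-1-en-1-yl]alumane | C[Al](C)/C=C(\C)CCC1=C(C)CCCC1(C)C | intermediate
21 | (2R)-6-bromo-2-methyl-2-[(1E,3E)-4-methyl-6-(2,6,6-trimethylcyclohex-1-en-1-yl)hexa-1,3-dien-1-yl]-3,4-dihydro-2H-chromene | CC1=C(CC/C(C)=C/C=C/[C@@]2(C)CCc3cc(Br)ccc3O2)C(C)(C)CCC1 | intermediate
22 | aryllithium: [(2R)-2-methyl-2-[(1E,3E)-4-methyl-6-(2,6,6-trimethylcyclohex-1-en-1-yl)hexa-1,3-dien-1-yl]-3,4-dihydro-2H-chromen-6-yl]lithium | CC1=C(CC/C(C)=C/C=C/[C@@]2(C)CCc3cc([Li])ccc3O2)C(C)(C)CCC1 | intermediate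
23 | (2R)-2-methyl-2-[(1E,3E)-4-methyl-6-(2,6,6-trimethylcyclohex-1-en-1-yl)hexa-1,3-dien-1-yl]-3,4-dihydro-2H-chromene-6-carboxylic acid | CC1=C(CC/C(C)=C/C=C/[C@@]2(C)CCc3cc(C(=O)O)ccc3O2)C(C)(C)CCC1 | target

**Step count**

Total: 14 steps. Longest linear sequence: 9 steps (steps 6 to 14).

**Steps most likely to fail**

Step 1. The Z-methyl group of 1 disfavours the s-cis conformer, so the cycloaddition may be outrun by Lewis-acid-induced oligomerisation of the diene or by stepwise [2+2] and ene pathways. The fallback sets out from 2 and comes back to the route at 4. The cuprate made from (4-methylpent-3-en-1-yl)magnesium bromide F1 (from commercial 5-bromo-2-methylpent-2-ene and Mg) and CuBr·SMe2 should add syn to 2 at −78 °C to give ethyl (2E)-3,7-dimethylocta-2,6-dienoate F2. Cation–olefin cyclisation of F2 (conc. H2SO4/HCO2H, 0 °C, or SnCl4, CH2Cl2) should close the ring to ethyl 2,6,6-trimethylcyclohex-2-ene-1-carboxylate F3. Equilibration with NaOEt in EtOH should then move the double bond into conjugation to give 4; this last equilibration is the least certain part of the fallback.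

Step 10. Enantiofacial discrimination in the cyclisation may be insufficient or of the wrong sense, and reversible ionisation of the product ether may erode the enantiomeric purity. The fallback sets out from 15 and comes back at 18. Sharpless asymmetric epoxidation of 15 (Ti(OiPr)4, L-(+)-diethyl tartrate, t-BuOOH, 4 Å sieves, CH2Cl2, −20 °C) should give [(2S,3S)-3-[2-(5-bromo-2-hydroxyphenyl)ethyl]-3-methyloxiran-2-yl]methanol F4 by the usual facial rule for E-allylic alcohols. Acid-catalysed (camphorsulfonic acid, CH2Cl2, 0 °C) 6-exo opening of the epoxide by the phenol at the tertiary carbon, with inversion, should give (1S)-1-[(2R)-6-bromo-2-methyl-3,4-dihydro-2H-chromen-2-yl]ethane-1,2-diol F5. Cleavage of F5 with NaIO4 (THF–H2O) gives 18.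

Step 13. Methyl transfer from residual AlMe3 may compete, transmetalation of the alkenylalane may be slow, or zerovalent palladium may ionise the tertiary allylic aryl ether and erode the stereocentre. The fallback sets out from 9 and 18 and comes back at 21. Alkenylalane 20 is quenched with I2 (THF, −30 °C) to give 2-[(3E)-4-iodo-3-methylbut-3-en-1-yl]-1,3,3-trimethylcyclohex-1-ene F6. Aldehyde 18 is converted by the boron variant of the Takai olefination (Cl2CHBpin, CrCl2, LiI, THF) into 2-[(E)-2-[(2R)-6-bromo-2-methyl-3,4-dihydro-2H-chromen-2-yl]ethenyl]-4,4,5,5-tetramethyl-1,3,2-dioxaborolane F7. Suzuki–Miyaura coupling of F6 with F7 (Pd(PPh3)4, aqueous K3PO4, THF, rt) should give 21 with retention of both olefin geometries.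

**Further compounds**

F1 | step 1 | (4-methylpent-3-en-1-yl)magnesium bromide | CC(C)=CCC[Mg]Br
F2 | step 1 | ethyl (2E)-3,7-dimethylocta-2,6-dienoate | CCOC(=O)/C=C(\C)CCC=C(C)C
F3 | step 1 | ethyl 2,6,6-trimethylcyclohex-2-ene-1-carboxylate (racemic) | CCOC(=O)C1C(C)=CCCC1(C)C
F4 | step 10 | [(2S,3S)-3-[2-(5-bromo-2-hydroxyphenyl)ethyl]-3-methyloxiran-2-yl]methanol | OC[C@@H]1O[C@@]1(C)CCc1cc(Br)ccc1O
F5 | step 10 | (1S)-1-[(2R)-6-bromo-2-methyl-3,4-dihydro-2H-chromen-2-yl]ethane-1,2-diol | OC[C@H](O)[C@@]1(C)CCc2cc(Br)ccc2O1
F6 | step 13 | 2-[(3E)-4-iodo-3-methylbut-3-en-1-yl]-1,3,3-trimethylcyclohex-1-ene | I/C=C(\C)CCC1=C(C)CCCC1(C)C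
F7 | step 13 | 2-[(E)-2-[(2R)-6-bromo-2-methyl-3,4-dihydro-2H-chromen-2-yl]ethenyl]-4,4,5,5-tetramethyl-1,3,2-dioxaborolane | CC1(C)OB(/C=C/[C@@]2(C)CCc3cc(Br)ccc3O2)OC1(C)C
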